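Ring C of the upper flavan unit is cut at C2–C3. The key step exploits that C2 carries O1 and ring B, so it can enter as the carbonyl carbon of an aryl 4-benzyloxybenzoate, while C3 is the CH= carbon of an ortho (S)-1-silyloxyallyl group: the titanium methylidene Cp2Ti=CH2 joins them in one carbonyl–olefin metathesis to a 4-silyloxyflav-2-ene. The C4 oxygen, set by asymmetric vinylation, then directs hydroboration of the O1–C2=C3 enol ether to the opposite face (2,3-trans) and finally leaves; the C4 cation is captured trans to the 3-hydroxyl by C6 of an 8-bromoafzelechin ether (ring D).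

Key step: step 3

Assumption: (+)-afzelechin (2R,3S) is bought as the natural flavan-3-ol, and Zn(CH=CH2)2 is used preformed and salt-free.

Step 1
Reactants: 1 4-(benzyloxy)-2-hydroxybenzaldehyde; 2 4-(benzyloxy)benzoyl chloride
Product: 3 5-(benzyloxy)-2-formylphenyl 4-(benzyloxy)benzoate
Conditions: Et3N, DMAP (cat.), CH2Cl2, 0 °C → rt
Reagents that add atoms: none
Why: Acylation of the phenol by the acid chloride under nucleophilic catalysis should give the aryl ester whose carbonyl carbon later becomes C2.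

Step 2
Reactants: 3 5-(benzyloxy)-2-formylphenyl 4-(benzyloxy)benzoate
Product: 5 5-(benzyloxy)-2-[(1S)-1-(tert-butyldimethylsilyloxy)prop-2-en-1-yl]phenyl 4-(benzyloxy)benzoate, via (S)-allylic alcohol 4 (not isolated)
Conditions: Zn(CH=CH2)2 (1.5 equiv), (−)-3-exo-(dimethylamino)isoborneol (5 mol %), toluene, 0 °C; then 2,6-lutidine, TBSOTf, −40 → 0 °C; aq. NH4Cl
Reagents that add atoms: divinylzinc, C=C[Zn]C=C; tert-butyldimethylsilyl trifluoromethanesulfonate, CC(C)(C)[Si](C)(C)OS(=O)(=O)C(F)(F)F
Why: The amino-alkoxide–zinc catalysed 1,2-addition of an organozinc should deliver the vinyl group to the Si face of the aldehyde and so set the future C4 carbinol as S, and silylation of the zinc alkoxide in the same flask forestalls migration of the neighbouring aroyl group.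

Step 3
Reactants: 5 5-(benzyloxy)-2-[(1S)-1-(tert-butyldimethylsilyloxy)prop-2-en-1-yl]phenyl 4-(benzyloxy)benzoate
Product: 7 (4S)-7-(benzyloxy)-2-[4-(benzyloxy)phenyl]-4-(tert-butyldimethylsilyloxy)-4H-chromene (the 4-silyloxyflav-2-ene), via aryl enol ether diene 6 (not isolated)
Conditions: Cp2Ti(μ-CH2)(μ-Cl)AlMe2 (Tebbe reagent, 4 equiv), pyridine (cat.), THF, 0 → 25 °C, then 65 °C
Reagents that add atoms: none
Why: Cp2Ti=CH2 first methylenates the aryl ester through an oxatitanacyclobutane to the enol ether 6; a second methylidene then exchanges with the terminal vinyl group (ethylene leaves), and the titanium alkylidene now on C3 undergoes [2+2] cycloaddition and cycloreversion with the enol ether C=CH2, which forms the C2=C3 bond. The closest known reaction types are the titanium-mediated cyclization of olefinic esters to cyclic enol ethers and the enol-ether ring-closing metathesis that turns 2-allylphenyl esters into 2-substituted 4H-chromenes. Ring C is closed as a six-membered ring by ring-closing metathesis, with both new sp2 carbons (C2 and C3) inside the ring. No stereocenter is formed, and the C4 stereocenter should survive because nothing in the flask deprotonates it. The step needs chemoselectivity for the single ester carbonyl (benzyl and silyl ethers are inert to the methylidene) and must avoid ionization of the doubly activated C4–O bond to a flavylium ion, which pyridine (it ties up Me2AlCl) and the bulky silyl group should secure.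

Step 4
Reactants: 7 (4S)-7-(benzyloxy)-2-[4-(benzyloxy)phenyl]-4-(tert-butyldimethylsilyloxy)-4H-chromene
Product: 8 (2R,3R,4R)-7-(benzyloxy)-2-[4-(benzyloxy)phenyl]-4-(tert-butyldimethylsilyloxy)chroman-3-ol (2,3-trans-3,4-trans)
Conditions: BH3·SMe2, THF, −20 → 0 °C; then NaOH (aq), H2O2, 0 °C
Reagents that add atoms: hydrogen peroxide, OO
Why: Hydroboration–oxidation should add B–H syn across the electron-rich enol ether with boron on C3 and from the face opposite the pseudoaxial C4 silyloxy group, and oxidation with retention then gives the 2,3-trans-3,4-trans alcohol, so that C4 sets C2 (R) and C3.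

Step 5
Reactants: 9 (+)-afzelechin
Product: 10 5,7,4'-tri-O-benzylafzelechin
Conditions: BnBr (3.3 equiv), K2CO3, DMF, 0 °C → rt
Reagents that add atoms: benzyl bromide, BrCc1ccccc1
Why: Williamson etherification with K2CO3 deprotonates only the three phenols, so the secondary 3-hydroxyl should stay free.

Step 6
Reactants: 10 5,7,4'-tri-O-benzylafzelechin
Product: 11 8-bromo-5,7,4'-tri-O-benzylafzelechin
Conditions: N-bromosuccinimide (1.0 equiv), CH2Cl2, −78 → 0 °C
Reagents that add atoms: N-bromosuccinimide, O=C1CCC(=O)N1Br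
Why: Electrophilic aromatic bromination of the phloroglucinol-type ring of 10 (ring D of the target) should go to C8, its more reactive position, which leaves C6 as the only nucleophilic carbon for step 7.

Step 7
Reactants: 8 (2R,3R,4R)-7-(benzyloxy)-2-[4-(benzyloxy)phenyl]-4-(tert-butyldimethylsilyloxy)chroman-3-ol; 11 8-bromo-5,7,4'-tri-O-benzylafzelechin
Product: 12 7,4'-di-O-benzylguibourtinidol-(4α→6)-8-bromo-5,7,4'-tri-O-benzylafzelechin
Conditions: 11 (3 equiv), TMSOTf (0.5 equiv), CH2Cl2, 4 Å molecular sieves, −78 → −40 °C; Et3N quench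
Reagents that add atoms: none
Why: Lewis-acid ionization of the C4 silyl ether should give the benzylic cation stabilized by O1 and the 7-benzyloxy group, which C6 of 11 attacks in a Friedel–Crafts alkylation from the face opposite the C3 hydroxyl, so the interflavan bond is formed 3,4-trans (C4 S in the target).

Step 8
Reactants: 12 7,4'-di-O-benzylguibourtinidol-(4α→6)-8-bromo-5,7,4'-tri-O-benzylafzelechin
Product: 13 guibourtinidol-(4α→6)-afzelechin (CNP0325116.1)
Conditions: H2 (1 atm), Pd(OH)2/C, Et3N, THF/MeOH, rt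
Reagents that add atoms: none
Why: Catalytic hydrogenolysis should cleave the five benzyl ethers and the aryl C–Br bond (Et3N takes up HBr) without touching the five stereocenters or the interflavan bond.

Compound list
1 | 4-(benzyloxy)-2-hydroxybenzaldehyde | O=Cc1ccc(OCc2ccccc2)cc1O | starting material
2 | 4-(benzyloxy)benzoyl chloride | O=C(Cl)c1ccc(OCc2ccccc2)cc1 | starting material
3 | 5-(benzyloxy)-2-formylphenyl 4-(benzyloxy)benzoate | O=Cc1ccc(OCc2ccccc2)cc1OC(=O)c1ccc(OCc2ccccc2)cc1 | intermediate
4 | 5-(benzyloxy)-2-[(1S)-1-hydroxyprop-2-en-1-yl]phenyl 4-(benzyloxy)benzoate (present as its zinc alkoxide) | C=C[C@H](O)c1ccc(OCc2ccccc2)cc1OC(=O)c1ccc(OCc2ccccc2)cc1 | intermediate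
5 | 5-(benzyloxy)-2-[(1S)-1-(tert-butyldimethylsilyloxy)prop-2-en-1-yl]phenyl 4-(benzyloxy)benzoate | C=C[C@H](O[Si](C)(C)C(C)(C)C)c1ccc(OCc2ccccc2)cc1OC(=O)c1ccc(OCc2ccccc2)cc1 | intermediate
6 | tert-butyl{[(1S)-1-(4-(benzyloxy)-2-{[1-(4-(benzyloxy)phenyl)ethenyl]oxy}phenyl)prop-2-en-1-yl]oxy}dimethylsilane | C=C[C@H](O[Si](C)(C)C(C)(C)C)c1ccc(OCc2ccccc2)cc1OC(=C)c1ccc(OCc2ccccc2)cc1 | intermediate
7 | (4S)-7-(benzyloxy)-2-[4-(benzyloxy)phenyl]-4-(tert-butyldimethylsilyloxy)-4H-chromene | CC(C)(C)[Si](C)(C)O[C@H]1C=C(c2ccc(OCc3ccccc3)cc2)Oc2cc(OCc3ccccc3)ccc21 | intermediate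
8 | (2R,3R,4R)-7-(benzyloxy)-2-[4-(benzyloxy)phenyl]-4-(tert-butyldimethylsilyloxy)chroman-3-ol | C(c1ccccc1)Oc1ccc([C@H]2Oc3cc(OCc4ccccc4)ccc3[C@@H](O[Si](C)(C)C(C)(C)C)[C@@H]2O)cc1 | intermediate
9 | (+)-afzelechin, (2R,3S)-2-(4-hydroxyphenyl)chromane-3,5,7-triol | Oc1cc(O)c2C[C@H](O)[C@@H](c3ccc(O)cc3)Oc2c1 | starting material
10 | 5,7,4'-tri-O-benzylafzelechin | C(c1ccccc1)Oc1cc(OCc2ccccc2)c2C[C@H](O)[C@@H](c3ccc(OCc4ccccc4)cc3)Oc2c1 | intermediate
11 | 8-bromo-5,7,4'-tri-O-benzylafzelechin | C(c1ccccc1)Oc1cc(OCc2ccccc2)c2C[C@H](O)[C@@H](c3ccc(OCc4ccccc4)cc3)Oc2c1Br | intermediate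
12 | 7,4'-di-O-benzylguibourtinidol-(4α→6)-8-bromo-5,7,4'-tri-O-benzylafzelechin | C(c1ccccc1)Oc1ccc([C@H]2Oc3cc(OCc4ccccc4)ccc3[C@@H](c3c(OCc4ccccc4)c(Br)c4c(c3OCc3ccccc3)C[C@H](O)[C@@H](c3ccc(OCc5ccccc5)cc3)O4)[C@@H]2O)cc1 | intermediate
13 | guibourtinidol-(4α→6)-afzelechin (CNP0325116.1) | Oc1ccc([C@H]2Oc3cc(O)ccc3[C@@H](c3c(O)cc4c(c3O)C[C@H](O)[C@@H](c3ccc(O)cc3)O4)[C@@H]2O)cc1 | target

Total step count: 8. Longest linear sequence: 6 steps (steps 1, 2, 3, 4, 7, 8).

Steps most likely to fail

Step 3. The substituted titanium alkylidene may form too slowly at the hindered allylic position, so that the reaction stops at the enol ether, or the aluminium Lewis acid may ionize the C4–O bond. The fallback separates the two events and closes the ring with a different, catalytic metal alkylidene. It sets out from 5: aluminium-free methylenation with Cp2TiMe2 (toluene, 65 °C) gives the aryl enol ether diene 6, which is isolated. Ring-closing metathesis of 6 with second-generation Grubbs catalyst (H2IMes)(PCy3)Cl2Ru=CHPh (toluene, 70 °C) then forms the C2=C3 bond and comes back to the route at 7. This fallback makes no compound outside the list (F0).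

Step 4. Borane may ionize the C4 silyloxy group of the flavylium pseudo-base ether (followed by hydride reduction at C4), or the C3 borane may eliminate with the C4 silyloxy group, so that the stereochemical relay is lost. The fallback forms the interflavan bond before the hydroboration and lets the C4 aryl group direct the borane. It sets out from 7: with 11 and a catalytic acid (camphorsulfonic acid, CH2Cl2, −40 °C) 7 is ionized on purpose to the flavylium ion, and C6 of 11 adds at C4. This should give 7,4'-di-O-benzyl-(4S)-4-(8-bromo-5,7,4'-tri-O-benzylafzelechin-6-yl)flav-2-ene F1 together with its (4R)-epimer F2, which is removed by chromatography; C4 is not controlled in this fallback. Hydroboration–oxidation of F1 (BH3·SMe2, THF; NaOH, H2O2) anti to the C4 aryl group comes back to the route at 12.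

Step 7. Attack by the hindered, bromine-deactivated C6 may be slow, so that the cation condenses with itself, or the nucleophile may approach from both faces of the cation (4α and 4β). The fallback adds neighbouring-group participation. It sets out from 8: acetylation (Ac2O, pyridine, DMAP) gives (2R,3R,4R)-7-(benzyloxy)-2-[4-(benzyloxy)phenyl]-4-(tert-butyldimethylsilyloxy)chroman-3-yl acetate F3. On ionization with TMSOTf its acetate should bridge C3 and C4 as an acetoxonium ion and force 11 to enter from the opposite face, which gives the 3-O-acetyl derivative of the protected dimer F4. Methanolysis (K2CO3, MeOH/THF) comes back to the route at 12.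

Further compounds
F0 | step 3 | none | none
F1 | step 4 | 7,4'-di-O-benzyl-(4S)-4-(8-bromo-5,7,4'-tri-O-benzylafzelechin-6-yl)flav-2-ene | C(c1ccccc1)Oc1ccc(C2=C[C@H](c3c(OCc4ccccc4)c(Br)c4c(c3OCc3ccccc3)C[C@H](O)[C@@H](c3ccc(OCc5ccccc5)cc3)O4)c3ccc(OCc4ccccc4)cc3O2)cc1
F2 | step 4 | 7,4'-di-O-benzyl-(4R)-4-(8-bromo-5,7,4'-tri-O-benzylafzelechin-6-yl)flav-2-ene | C(c1ccccc1)Oc1ccc(C2=C[C@@H](c3c(OCc4ccccc4)c(Br)c4c(c3OCc3ccccc3)C[C@H](O)[C@@H](c3ccc(OCc5ccccc5)cc3)O4)c3ccc(OCc4ccccc4)cc3O2)cc1
F3 | step 7 | (2R,3R,4R)-7-(benzyloxy)-2-[4-(benzyloxy)phenyl]-4-(tert-butyldimethylsilyloxy)chroman-3-yl acetate | C(c1ccccc1)Oc1ccc([C@H]2Oc3cc(OCc4ccccc4)ccc3[C@@H](O[Si](C)(C)C(C)(C)C)[C@@H]2OC(C)=O)cc1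
F4 | step 7 | 3-O-acetyl-7,4'-di-O-benzylguibourtinidol-(4α→6)-8-bromo-5,7,4'-tri-O-benzylafzelechin | C(c1ccccc1)Oc1ccc([C@H]2Oc3cc(OCc4ccccc4)ccc3[C@@H](c3c(OCc4ccccc4)c(Br)c4c(c3OCc3ccccc3)C[C@H](O)[C@@H](c3ccc(OCc5ccccc5)cc3)O4)[C@@H]2OC(C)=O)cc1
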